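Numbering used throughout: lactone atoms O1, C2 (carbonyl), C3, C4, C5 (OCH2); C6 is the exocyclic methine and C7 the benzylic CH2. Ring A is the 4‑oxygenated 3‑methoxyphenyl ring, ring B the 3,4‑dioxygenated 5‑methoxyphenyl ring. TIPS = triisopropylsilyl, TBS = tert‑butyldimethylsilyl. Compounds are numbered 1–18 in the order they appear in the steps; 18 is the target.

## Analysis of the target

Target 18 is (3Z,4S)-3-(3,4-dihydroxy-5-methoxybenzylidene)-4-(4-hydroxy-3-methoxybenzyl)dihydrofuran-2(3H)-one. It has a single γ‑butyrolactone ring, with ring A attached to C4 through C7 and ring B attached to C3 through the exocyclic C3=C6 double bond. There is one stereocentre, C4 (S), and one stereogenic double bond whose Z geometry places ring B on the side of the lactone carbonyl. This is the less conjugated, less stable isomer, so equilibration cannot deliver it. The sensitive groups are a guaiacol and an air‑sensitive catechol, an arylidene lactone that is a Michael acceptor and isomerises under light, nucleophiles or base (especially once the para‑hydroxyl of ring B is ionised), and the C4–H bond, which is the γ‑hydrogen of the enoate. The difficulty is that C4 is an isolated stereocentre with no neighbouring heteroatom to direct its formation, and that the alkene geometry must be set against the thermodynamic preference. The strategy rests on reading C5–C4–C7 as the three‑carbon skeleton of epichlorohydrin 2 and C3–C2 as a unit supplied by malonate 1. If C3 and C7 are tied together for a time in a cyclopropane (bicyclic lactone 6), C7 stays electrophilic and can later accept ring A as a nucleophile, while C4 is never touched again.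

## Retrosynthetic reasoning

18 from 17 (O–Si bonds). The three phenols are unmasked last. Silyl ethers are chosen because their removal needs neither hydrogenation (the alkene), strong Lewis acid (the methyl ethers) nor base (the Z alkene). Ring A carries the more robust TIPS group because it has to pass through the organometallic and the hot dealkoxycarbonylation steps; ring B carries two TBS groups.

17 from 16 (no bond cut, only geometry). Condensation chemistry delivers the E isomer 16, so the Z isomer is traced back to it by a photochemical isomerisation. Placing this on the fully silylated compound keeps the oxidisable phenols out of the irradiation.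

16 from 11 and 13 (C3=C6). This is the only carbon–carbon bond holding ring B, and the α‑carbon of lactone 11 is its only acidic position. An aldol addition gives 14, and elimination through mesylate 15 gives the alkene. The two new sp3 centres of 14 disappear again, so their control is not needed. Aldehyde 13 comes from 12 by double silylation.

11 from 10 (C3–CO2Me). The extra ester is the second carboxyl of the malonate. It is needed earlier to activate the cyclopropane twice over, and it is removed once that job is done. C4 is not enolisable and is unaffected.

10 from 6 and 9 (C7–aryl). Cutting here puts the electrophile on C7 and the nucleophile on the electron‑rich ring A, which is the natural polarity of both partners. The forward reaction is a copper‑catalysed homoconjugate opening of the cyclopropane at its CH2 by aryl Grignard reagent 9, made from bromide 8 and ultimately from phenol 7. The C3–C7 bond breaks and C4 keeps its configuration.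

6 from 1 and 2 (C3–C7, O1–C5, C3–C4, O1–C2). All four bonds form in one operation from two commodity chemicals, through 3, 4 and 5. The oxygen‑bearing carbon of 2 undergoes exactly one SN2 inversion when the malonate carbon replaces oxygen, and it becomes C4 of the target. Following the descriptors through the priority changes, (S)-2 gives (1R,5S)-6 and hence (4S)-18.

## Alternatives that were turned down

Alternative 1: The lactone is disconnected at C3–C4 back to an acyclic ester A1, the arylpropiolate of a silyl‑protected coniferyl alcohol. In the forward sense A1 would be cyclised under hydrogen with [Rh(cod)2]OTf and one enantiomer of BINAP. Oxidative coupling of alkyne and alkene gives a rhodacyclopentene, and hydrogenolysis delivers hydrogen to C6 and C7, giving A2, the tris‑TBS ether of the target.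
- In favour: one step closes the ring, sets C4 and gives the Z alkene for mechanistic reasons, because the vinyl–rhodium bond is cis to the new C3–C4 bond and ring B therefore ends up cis to the carbonyl. On alkene geometry this plan is clearly stronger than the chosen one, and it is convergent.
- Against: the ester tether prefers the conformation that holds alkyne and alkene apart. The alkene is a 1,2‑disubstituted, electron‑rich styrene rather than a terminal one. The cinnamyl ester can ionise on low‑valent rhodium, simple hydrogenation competes, and the enantioselectivity rests entirely on the ligand for a substrate class not shown to work.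
- Comparison: the chosen route accepts an extra isomerisation step in exchange for an absolute configuration taken from the chiral pool and carbon–carbon bond formations that each have close precedent.

Alternative 2: The ring oxygen is removed retrosynthetically, leading to the prochiral cyclobutanone A3. A Baeyer–Villiger monooxygenase would insert oxygen next to one of the two enantiotopic CH2 groups and give the S lactone A4.
- In favour: mild aqueous conditions, oxygen as the oxidant, a free phenol tolerated, and 3‑substituted cyclobutanones are good substrates for these enzymes. On early protecting‑group economy and on the oxidant it is at least as good as the chosen plan.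
- Against: A3 needs its own synthesis of about three steps (ketene cycloaddition to an allylarene and dechlorination). The enzyme giving the S enantiomer with high selectivity for a guaiacyl‑substituted substrate would have to be found by screening. A4 is only the desilylated analogue of 11, so phenol protection and the whole endgame (aldol, dehydration, photoisomerisation) remain.
- Comparison: the chosen route reaches the same stage in three linear steps with the sense of induction fixed by the reagent and not by an enzyme panel.

Alternative 3: The lactone is opened at O1–C5 to the oxetanyl acrylic acid A5. A chiral phosphoric acid would activate the oxetane, and the carboxyl oxygen would attack one enantiotopic CH2 to give the hydroxymethyl lactone A6.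
- In favour: organocatalytic, and the C3=C6 bond is already in place.
- Against: A6 carries a hydroxymethyl group at C7, so the C7–aryl bond would have to be made by an sp3–sp2 coupling on a Michael acceptor with an acidic γ‑hydrogen at C4, where activation of the alcohol invites elimination through the dienolate. A5 is itself a multistep target. The alkene comes out E, so the photoisomerisation is still needed. Intramolecular oxetane opening by a hindered acrylic acid is at the edge of what this catalysis has shown.
- Comparison: the chosen route delivers C7 directly as an electrophilic cyclopropane carbon ready for ring A, with no functional‑group interconversion at that position.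

Key step: step 1

Remark: 10, 14 and 15 are expected as mixtures at the labile C3 centre or at the carbinol carbon C6. Names and SMILES show the expected trans C3 isomer and leave C6 undefined, because these centres are destroyed in steps 4 and 7.

## Route

Step 1
Reactants: 1 dimethyl malonate; 2 (S)-epichlorohydrin
Product: 6 methyl (1R,5S)-2-oxo-3-oxabicyclo[3.1.0]hexane-1-carboxylate, via chlorohydrin alkoxide 3 (not isolated), via epoxy malonate 4 (not isolated), via cyclopropylmethanol diester 5 (not isolated)
Conditions: NaOMe (1.0 equiv), 1 (1.2 equiv), MeOH, rt; 2 added slowly; then reflux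
Reagents that add atoms: none
Why: This is the known malonate–epichlorohydrin annulation, a tandem alkylation, cyclopropanation and lactonisation that gives 2-oxo-3-oxabicyclo[3.1.0]hexane-1-carboxylates. The sodium salt of 1 opens the epoxide of 2 at its unsubstituted CH2 (the future C7) to give alkoxide 3, which closes onto the CH2Cl carbon with loss of chloride to give epoxide 4 and so makes the future O1–C5 bond. The regenerated malonate anion of 4 attacks the stereogenic epoxide carbon in a 3-exo-tet SN2 closure with inversion, forming C3–C4 and cyclopropane 5. The freed alkoxide then acylates the ester cis to it (5-exo-trig addition–elimination), forming O1–C2 and the lactone. The configuration at C5 of 6 comes from the chiral‑pool centre of 2 through that single inversion. The configuration at C1 follows from it, because only the cis‑fused bicycle can form. The step needs the first attack to go to the epoxide CH2 and not to C–Cl, since the two paths lead to enantiomers; the strained, methanol‑activated epoxide is a much better electrophile for the soft malonate anion than a primary alkyl chloride. A slight excess of 1 over base keeps free methoxide low, so that neither 2 nor the activated cyclopropane of 6 is consumed by it.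

Step 2
Reactants: 7 4-bromo-2-methoxyphenol
Product: 8 (4-bromo-2-methoxyphenoxy)triisopropylsilane
Conditions: TIPSCl, imidazole, DMF, rt
Reagents that add atoms: triisopropylsilyl chloride, CC(C)[Si](Cl)(C(C)C)C(C)C
Why: Standard imidazole‑promoted O‑silylation of a phenol; the hindered TIPS ether is chosen to withstand the Grignard reagent, hot wet DMSO and amide bases while remaining cleavable by fluoride.

Step 3
Reactants: 8 (4-bromo-2-methoxyphenoxy)triisopropylsilane; 6 methyl (1R,5S)-2-oxo-3-oxabicyclo[3.1.0]hexane-1-carboxylate
Product: 10 methyl (3R,4S)-4-{[3-methoxy-4-(triisopropylsilyloxy)phenyl]methyl}-2-oxooxolane-3-carboxylate, via aryl Grignard reagent 9 (not isolated)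
Conditions: Mg, THF, 50 °C (8 to 9, 2 equiv); CuI (10 mol %), −40 °C; 6 in THF, −40 → −15 °C; aq NH4Cl
Reagents that add atoms: none
Why: Copper‑catalysed homoconjugate addition of an aryl Grignard reagent to a doubly activated cyclopropane: the arylcopper species attacks the unsubstituted CH2 (C7) in an SN2‑like way, C3–C7 breaks, and the charge ends up in a malonate‑type enolate that resists further addition. C4 is not involved and keeps its S configuration; protonation should give mainly the trans C3 epimer, which is of no consequence.

Step 4
Reactants: 10 methyl (3R,4S)-4-{[3-methoxy-4-(triisopropylsilyloxy)phenyl]methyl}-2-oxooxolane-3-carboxylate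
Product: 11 (4S)-4-{[3-methoxy-4-(triisopropylsilyloxy)phenyl]methyl}oxolan-2-one
Conditions: LiCl, H2O (2 equiv), DMSO, 140 °C
Reagents that add atoms: none
Why: Krapcho demethoxycarbonylation: chloride demethylates the ester by SN2 at the methyl group, the carboxylate α to the lactone carbonyl loses CO2, and water protonates the lactone enolate. The medium is neutral, so the hindered aryl silyl ether and the non‑enolisable C4 centre should survive.

Step 5
Reactants: 12 3,4-dihydroxy-5-methoxybenzaldehyde
Product: 13 3,4-bis(tert-butyldimethylsilyloxy)-5-methoxybenzaldehyde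
Conditions: TBSCl (2.5 equiv), imidazole, DMF, rt
Reagents that add atoms: tert-butyldimethylsilyl chloride, CC(C)(C)[Si](C)(C)Cl
Why: Double O‑silylation of the catechol under standard conditions; the aldehyde is unaffected and the product has no acidic hydrogen left to quench an enolate.

Step 6
Reactants: 11 (4S)-4-{[3-methoxy-4-(triisopropylsilyloxy)phenyl]methyl}oxolan-2-one; 13 3,4-bis(tert-butyldimethylsilyloxy)-5-methoxybenzaldehyde
Product: 14 (3R,4S)-3-{[3,4-bis(tert-butyldimethylsilyloxy)-5-methoxyphenyl](hydroxy)methyl}-4-{[3-methoxy-4-(triisopropylsilyloxy)phenyl]methyl}oxolan-2-one (mixture at the carbinol carbon)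
Conditions: LiN(iPr)2, THF, −78 °C; 13, −78 °C; AcOH, −78 °C
Reagents that add atoms: none
Why: Aldol addition of the lithium enolate of a β‑substituted γ‑butyrolactone to a non‑enolisable aryl aldehyde; the aldehyde approaches anti to the C4 benzyl group, so C3 forms trans to C4. The carbinol centre forms unselectively, which does not matter because C3 and C6 both become sp2 in step 7.

Step 7
Reactants: 14 (3R,4S)-3-{[3,4-bis(tert-butyldimethylsilyloxy)-5-methoxyphenyl](hydroxy)methyl}-4-{[3-methoxy-4-(triisopropylsilyloxy)phenyl]methyl}oxolan-2-one
Product: 16 (3E,4S)-3-{[3,4-bis(tert-butyldimethylsilyloxy)-5-methoxyphenyl]methylidene}-4-{[3-methoxy-4-(triisopropylsilyloxy)phenyl]methyl}oxolan-2-one, via benzylic mesylate 15 (not isolated)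
Conditions: MsCl, Et3N, CH2Cl2, 0 °C; then DBU, 0 °C → rt
Reagents that add atoms: none
Why: Mesylation of the benzylic alcohol followed by base‑induced E1cB elimination across C3–C6; the conjugated E isomer, with ring B anti to the carbonyl, should predominate, and any Z isomer formed is simply 17 and is carried on. Exposure to DBU is kept short and cold so that the γ‑hydrogen at C4 is not removed.

Step 8
Reactants: 16 (3E,4S)-3-{[3,4-bis(tert-butyldimethylsilyloxy)-5-methoxyphenyl]methylidene}-4-{[3-methoxy-4-(triisopropylsilyloxy)phenyl]methyl}oxolan-2-one
Product: 17 (3Z,4S)-3-{[3,4-bis(tert-butyldimethylsilyloxy)-5-methoxyphenyl]methylidene}-4-{[3-methoxy-4-(triisopropylsilyloxy)phenyl]methyl}oxolan-2-one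
Conditions: hν (350 nm lamps or Pyrex‑filtered medium‑pressure Hg lamp), degassed MeCN, dilute, rt; chromatography, recovered 16 re‑irradiated
Reagents that add atoms: none
Why: Photochemical E‑to‑Z isomerisation of an α‑arylidene lactone (a cinnamate‑type chromophore): the excited state relaxes through a twisted geometry to both isomers. The Z isomer, whose aryl ring is pushed out of conjugation by the ring‑locked carbonyl, should absorb less at the chosen wavelength and therefore accumulate. C4 takes no part.

Step 9
Reactants: 17 (3Z,4S)-3-{[3,4-bis(tert-butyldimethylsilyloxy)-5-methoxyphenyl]methylidene}-4-{[3-methoxy-4-(triisopropylsilyloxy)phenyl]methyl}oxolan-2-one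
Product: 18 (3Z,4S)-3-[(3,4-dihydroxy-5-methoxyphenyl)methylidene]-4-[(4-hydroxy-3-methoxyphenyl)methyl]oxolan-2-one
Conditions: Bu4NF, AcOH (1:1, 3.5 equiv), THF, 0 °C, Ar, exclusion of light
Reagents that add atoms: none
Why: Fluoride cleavage of three aryl silyl ethers, which are good leaving groups at silicon. Acetic acid keeps the phenols protonated, which should suppress both Z‑to‑E equilibration through the ring B para‑phenoxide and autoxidation of the catechol.

## Compound list

1 | dimethyl malonate | COC(=O)CC(=O)OC | starting material
2 | (S)-epichlorohydrin, (2S)-2-(chloromethyl)oxirane | ClC[C@@H]1CO1 | starting material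
3 | dimethyl 2-[(2S)-3-chloro-2-hydroxypropyl]propanedioate (present as its sodium alkoxide) | ClC[C@@H](O)CC(C(=O)OC)C(=O)OC | intermediate
4 | dimethyl 2-{[(2S)-oxiran-2-yl]methyl}propanedioate | COC(=O)C(C[C@H]1CO1)C(=O)OC | intermediate
5 | dimethyl (2S)-2-(hydroxymethyl)cyclopropane-1,1-dicarboxylate (present as its sodium alkoxide) | OC[C@H]1CC1(C(=O)OC)C(=O)OC | intermediate
6 | methyl (1R,5S)-2-oxo-3-oxabicyclo[3.1.0]hexane-1-carboxylate | C1[C@@H]2COC(=O)[C@]12C(=O)OC | intermediate
7 | 4-bromo-2-methoxyphenol | COc1cc(Br)ccc1O | starting material
8 | (4-bromo-2-methoxyphenoxy)triisopropylsilane | COc1cc(Br)ccc1O[Si](C(C)C)(C(C)C)C(C)C | intermediate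
9 | [3-methoxy-4-(triisopropylsilyloxy)phenyl]magnesium bromide | COc1cc([Mg]Br)ccc1O[Si](C(C)C)(C(C)C)C(C)C | intermediate
10 | methyl (3R,4S)-4-{[3-methoxy-4-(triisopropylsilyloxy)phenyl]methyl}-2-oxooxolane-3-carboxylate | COc1cc(C[C@@H]2COC(=O)[C@H]2C(=O)OC)ccc1O[Si](C(C)C)(C(C)C)C(C)C | intermediate
11 | (4S)-4-{[3-methoxy-4-(triisopropylsilyloxy)phenyl]methyl}oxolan-2-one | COc1cc(C[C@@H]2COC(=O)C2)ccc1O[Si](C(C)C)(C(C)C)C(C)C | intermediate
12 | 3,4-dihydroxy-5-methoxybenzaldehyde (5-hydroxyvanillin) | COc1cc(C=O)cc(O)c1O | starting material
13 | 3,4-bis(tert-butyldimethylsilyloxy)-5-methoxybenzaldehyde | COc1cc(C=O)cc(O[Si](C)(C)C(C)(C)C)c1O[Si](C)(C)C(C)(C)C | intermediate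
14 | (3R,4S)-3-{[3,4-bis(tert-butyldimethylsilyloxy)-5-methoxyphenyl](hydroxy)methyl}-4-{[3-methoxy-4-(triisopropylsilyloxy)phenyl]methyl}oxolan-2-one | COc1cc(C[C@@H]2COC(=O)[C@H]2C(O)c2cc(O[Si](C)(C)C(C)(C)C)c(O[Si](C)(C)C(C)(C)C)c(OC)c2)ccc1O[Si](C(C)C)(C(C)C)C(C)C | intermediate
15 | [3,4-bis(tert-butyldimethylsilyloxy)-5-methoxyphenyl][(3R,4S)-4-{[3-methoxy-4-(triisopropylsilyloxy)phenyl]methyl}-2-oxooxolan-3-yl]methyl methanesulfonate | COc1cc(C[C@@H]2COC(=O)[C@H]2C(OS(C)(=O)=O)c2cc(O[Si](C)(C)C(C)(C)C)c(O[Si](C)(C)C(C)(C)C)c(OC)c2)ccc1O[Si](C(C)C)(C(C)C)C(C)C | intermediate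
16 | (3E,4S)-3-{[3,4-bis(tert-butyldimethylsilyloxy)-5-methoxyphenyl]methylidene}-4-{[3-methoxy-4-(triisopropylsilyloxy)phenyl]methyl}oxolan-2-one | COc1cc(C[C@@H]2COC(=O)/C2=C/c2cc(O[Si](C)(C)C(C)(C)C)c(O[Si](C)(C)C(C)(C)C)c(OC)c2)ccc1O[Si](C(C)C)(C(C)C)C(C)C | intermediate
17 | (3Z,4S)-3-{[3,4-bis(tert-butyldimethylsilyloxy)-5-methoxyphenyl]methylidene}-4-{[3-methoxy-4-(triisopropylsilyloxy)phenyl]methyl}oxolan-2-one | COc1cc(C[C@@H]2COC(=O)/C2=C\c2cc(O[Si](C)(C)C(C)(C)C)c(O[Si](C)(C)C(C)(C)C)c(OC)c2)ccc1O[Si](C(C)C)(C(C)C)C(C)C | intermediate
18 | (3Z,4S)-3-[(3,4-dihydroxy-5-methoxyphenyl)methylidene]-4-[(4-hydroxy-3-methoxyphenyl)methyl]oxolan-2-one | COc1cc(C[C@@H]2COC(=O)/C2=C\c2cc(O)c(O)c(OC)c2)ccc1O | target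

## Step count and least certain steps

Total step count: 9. Longest linear sequence: 7 steps (1, 3, 4, 6, 7, 8, 9); steps 2 and 5 prepare the two aryl partners.

Step 1 (key step). The most likely failure is partial loss of enantiomeric purity. It can arise from direct displacement of chloride by the malonate anion, which feeds the enantiomeric series, or from reversible chloride opening of 2 through a symmetrical dichloro alkoxide. Methoxide can also consume 2, and the product's activated cyclopropane can be opened by excess nucleophile. Fallback: start from 1 and use an electrophile whose first site of attack is unambiguous. Commercial (S)-glycidol is converted with Tf2O and 2,6-lutidine into (R)-glycidyl trifluoromethanesulfonate F1. The sodium salt of 1 (NaH, THF, −20 °C) displaces the triflate directly and gives 4 as an isolated compound. NaOMe in MeOH then takes 4 through 5 to 6, where the route is rejoined.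

Step 3. The Grignard reagent may add to the ester or lactone carbonyl instead of the cyclopropane, or attack the substituted cyclopropane carbon, if transmetalation to copper is slow; the electron‑rich aryl group may also homocouple. Fallback: starting from 6, reverse the order of events at C7. The cyclopropane is opened with iodide (Me3SiCl, NaI, MeCN) to give methyl (3R,4S)-4-(iodomethyl)-2-oxooxolane-3-carboxylate F2. F2 is then joined to aryl bromide 8 by a nickel‑catalysed reductive cross‑electrophile coupling (NiI2, 4,4'-di-tert-butyl-2,2'-bipyridine, Zn, DMA), which uses no basic organometallic reagent. This returns to 10.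

Step 4. Hot wet DMSO with a salt may cleave the aryl silyl ether or open the lactone hydrolytically before decarboxylation is complete. Fallback: starting from 10, hydrolyse the methyl ester under neutral conditions with Me3SnOH in 1,2-dichloroethane at 80 °C to give (3R,4S)-4-{[3-methoxy-4-(triisopropylsilyloxy)phenyl]methyl}-2-oxooxolane-3-carboxylic acid F3. F3 is decarboxylated by heating in toluene, which returns to 11.

Step 8. The photostationary mixture may not be rich enough in the Z isomer. Photodimerisation across C3=C6 or photo‑oxidation of the electron‑rich arenes may compete at practical concentrations. Fallback: set the geometry kinetically and bypass 14–16. Starting from 11, the lithium enolate (LiN(iPr)2, 2 equiv) is phosphonylated with bis(2,2,2-trifluoroethyl) phosphorochloridate to give (3S,4R)-3-[bis(2,2,2-trifluoroethoxy)phosphoryl]-4-{[3-methoxy-4-(triisopropylsilyloxy)phenyl]methyl}oxolan-2-one F4. A Still–Gennari‑type Horner–Wadsworth–Emmons reaction of F4 with 13 (KN(SiMe3)2, 18-crown-6, THF, −78 °C) should place ring B cis to the carbonyl and give 17 directly.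

Step 9. Fluoride treatment may ionise the ring B para‑hydroxyl; the quinone‑methide character of that phenoxide lowers the rotational barrier of C3=C6, so the alkene may drift back to E. The free catechol may also oxidise during work‑up. Fallback: starting from 16, desilylate first under the same buffered conditions, where geometry is not at stake, to give the E‑configured triphenol (3E,4S)-3-[(3,4-dihydroxy-5-methoxyphenyl)methylidene]-4-[(4-hydroxy-3-methoxyphenyl)methyl]oxolan-2-one F5. F5 is then irradiated in degassed MeCN as the very last operation, so that no reagent follows formation of the Z alkene; chromatography gives 18.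

## Further compounds

F1 | step 1 | [(2R)-oxiran-2-yl]methyl trifluoromethanesulfonate | FC(F)(F)S(=O)(=O)OC[C@H]1CO1
F2 | step 3 | methyl (3R,4S)-4-(iodomethyl)-2-oxooxolane-3-carboxylate | IC[C@@H]1COC(=O)[C@H]1C(=O)OC
F3 | step 4 | (3R,4S)-4-{[3-methoxy-4-(triisopropylsilyloxy)phenyl]methyl}-2-oxooxolane-3-carboxylic acid | COc1cc(C[C@@H]2COC(=O)[C@H]2C(=O)O)ccc1O[Si](C(C)C)(C(C)C)C(C)C
F4 | step 8 | (3S,4R)-3-[bis(2,2,2-trifluoroethoxy)phosphoryl]-4-{[3-methoxy-4-(triisopropylsilyloxy)phenyl]methyl}oxolan-2-one | COc1cc(C[C@@H]2COC(=O)[C@H]2P(=O)(OCC(F)(F)F)OCC(F)(F)F)ccc1O[Si](C(C)C)(C(C)C)C(C)C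
F5 | step 9 | (3E,4S)-3-[(3,4-dihydroxy-5-methoxyphenyl)methylidene]-4-[(4-hydroxy-3-methoxyphenyl)methyl]oxolan-2-one | COc1cc(C[C@@H]2COC(=O)/C2=C/c2cc(O)c(O)c(OC)c2)ccc1O
A1 | alternative 1 | (2E)-3-[4-(tert-butyldimethylsilyloxy)-3-methoxyphenyl]prop-2-en-1-yl 3-[3,4-bis(tert-butyldimethylsilyloxy)-5-methoxyphenyl]prop-2-ynoate | COc1cc(/C=C/COC(=O)C#Cc2cc(O[Si](C)(C)C(C)(C)C)c(O[Si](C)(C)C(C)(C)C)c(OC)c2)ccc1O[Si](C)(C)C(C)(C)C
A2 | alternative 1 | (3Z,4S)-3-{[3,4-bis(tert-butyldimethylsilyloxy)-5-methoxyphenyl]methylidene}-4-{[4-(tert-butyldimethylsilyloxy)-3-methoxyphenyl]methyl}oxolan-2-one | COc1cc(C[C@@H]2COC(=O)/C2=C\c2cc(O[Si](C)(C)C(C)(C)C)c(O[Si](C)(C)C(C)(C)C)c(OC)c2)ccc1O[Si](C)(C)C(C)(C)C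
A3 | alternative 2 | 3-[(4-hydroxy-3-methoxyphenyl)methyl]cyclobutan-1-one | COc1cc(CC2CC(=O)C2)ccc1O
A4 | alternative 2 | (4S)-4-[(4-hydroxy-3-methoxyphenyl)methyl]oxolan-2-one | COc1cc(C[C@@H]2COC(=O)C2)ccc1O
A5 | alternative 3 | (2E)-3-[3,4-bis(tert-butyldimethylsilyloxy)-5-methoxyphenyl]-2-(oxetan-3-yl)prop-2-enoic acid | OC(=O)/C(=C/c1cc(O[Si](C)(C)C(C)(C)C)c(O[Si](C)(C)C(C)(C)C)c(OC)c1)C1COC1
A6 | alternative 3 | (3E,4R)-3-{[3,4-bis(tert-butyldimethylsilyloxy)-5-methoxyphenyl]methylidene}-4-(hydroxymethyl)oxolan-2-one | OC[C@@H]1COC(=O)/C1=C/c1cc(O[Si](C)(C)C(C)(C)C)c(O[Si](C)(C)C(C)(C)C)c(OC)c1
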